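## Retrosynthetic overview
- The target is the all-trans (2,3-trans; 3,4-trans) 2-aryl-3-hydroxymethyl-4-aroyl-THF. It comes from global hydrogenolytic debenzylation of the tri-O-benzyl ketone **11**; the α-keto C4 centre is set thermodynamically by epimerisation (**10** → **11**).
- C3 and its CH2OH come from an anti-selective photoredox decarboxylative Giese addition of BnOCH2• to the chiral 2-aryl-4-aroyl-2,5-dihydrofuran enone **9**. This replaces the usual lactone-alkylation approach.
- The only ring formed is the THF, by RCM of diene ether **8**. **8** is a Williamson coupling of the CBS-derived (S)-1-arylallyl alcohol **5** with a Morita–Baylis–Hillman (MBH)-derived 2-(bromomethyl) aryl enone **7**.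
- **5** and **7** both come from the aryl vinyl ketone **4**, which is made from syringaldehyde.

Assumptions:
- Only substrates are numbered; reagents are given with SMILES in each step.
- (R)-Me-CBS is assumed to give the (S)-carbinol from this aryl vinyl ketone, by analogy with acetophenone. This is checked by chiral HPLC or Mosher analysis.

## Route

**Step 1**
Reactants: **1** syringaldehyde (4-hydroxy-3,5-dimethoxybenzaldehyde)
Product: **2** 4-(benzyloxy)-3,5-dimethoxybenzaldehyde
Conditions: BnBr, K2CO3, DMF, rt, 12 h
Reagents that add atoms: benzyl bromide, BrCc1ccccc1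
Why: Williamson O-benzylation gives a phenol protecting group that survives every later step (Grignard, NaH, Ru carbene, photoredox) and comes off in the last step.

**Step 2**
Reactants: **2**
Product: **3** (±)-1-[4-(benzyloxy)-3,5-dimethoxyphenyl]prop-2-en-1-ol
Conditions: CH2=CHMgBr, THF, 0 °C, 1 h
Reagents that add atoms: vinylmagnesium bromide, C=C[Mg]Br
Why: Grignard 1,2-addition to the aldehyde; the stereocentre is racemic and is destroyed in step 3.

**Step 3**
Reactants: **3**
Product: **4** 1-[4-(benzyloxy)-3,5-dimethoxyphenyl]prop-2-en-1-one (aryl vinyl ketone)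
Conditions: activated MnO2, CH2Cl2, rt, 6 h
Reagents that add atoms: none
Why: MnO2 selectively oxidises the benzylic/allylic alcohol. The enone is used promptly because it polymerises on storage.

**Step 4**
Reactants: **4**
Product: **5** (S)-1-[4-(benzyloxy)-3,5-dimethoxyphenyl]prop-2-en-1-ol
Conditions: (R)-Me-CBS (10 mol%), catecholborane, toluene, −78 °C, 4 h
Reagents that add atoms: none (only H is added)
Why: Corey–Itsuno (CBS) reduction is 1,2-selective on enones and sets the C2 stereocentre (S) with the aryl group as the large substituent. This is the only enantio-determining step of the route.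

**Step 5**
Reactants: **4**
Product: **6** 2-(hydroxymethyl)-1-aryl-prop-2-en-1-one (aryl = 4-benzyloxy-3,5-dimethoxyphenyl)
Conditions: 37% aq. HCHO (5 equiv), DABCO (0.3 equiv), dioxane/H2O, rt, 24 h
Reagents that add atoms: formaldehyde, C=O
Why: Morita–Baylis–Hillman hydroxymethylation of a vinyl ketone, which is an activated substrate, gives the α-hydroxymethyl enone.

**Step 6**
Reactants: **6**
Product: **7** 2-(bromomethyl)-1-aryl-prop-2-en-1-one
Conditions: PBr3, Et2O, 0 °C, 1 h; used crude
Reagents that add atoms: phosphorus tribromide, BrP(Br)Br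
Why: Allylic alcohol to allylic bromide (standard MBH-alcohol bromination), giving a reactive electrophile for step 7.

**Step 7**
Reactants: **5** (S)-allylic alcohol + **7** allylic bromide
Product: **8** (S)-diene ether, CH2=CH–CH(Ar)–O–CH2–C(=CH2)–C(=O)Ar
Conditions: NaH (1.2 equiv), THF, 0 °C → rt, 3 h
Reagents that add atoms: none (NaH is only a base)
Why: Williamson etherification. SN2 and SN2′ attack on the symmetric 2-substituted allyl bromide give the same product, and the carbinol centre is not touched, so (S) is retained.

**Step 8**
Reactants: **8**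
Product: **9** (S)-[2-aryl-2,5-dihydrofuran-4-yl](aryl)methanone, i.e. O=C(Ar)C1=C[C@@H](Ar)OC1
Conditions: Hoveyda–Grubbs II (5 mol%), toluene (0.01 M), 60 °C, 3 h
Reagents that add atoms: none (ethylene is lost)
Why: Ring-closing metathesis forms the THF ring as a conjugated enone. The 5-membered ring closes preferentially over cross-metathesis at high dilution; no new stereocentre forms and C2 is retained.

**Step 9**
Reactants: **9**
Product: **10** 2,3-trans-3-(benzyloxymethyl)-4-aroyl-2-aryl-THF (C4 as an epimeric mixture)
Conditions: [Ir{dF(CF3)ppy}2(dtbbpy)]PF6 (1 mol%), BnOCH2CO2H (2 equiv), Cs2CO3 (1 equiv), DMF, blue LEDs, rt, 16 h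
Reagents that add atoms: 2-(benzyloxy)acetic acid, OC(=O)COCc1ccccc1
Why: Photoredox decarboxylative Giese (conjugate) addition of the nucleophilic BnOCH2• radical to the β-carbon C3 of the enone. The radical approaches anti to the adjacent C2-aryl group, which sets C3 trans to C2 (3R).
The resulting α-keto radical is reduced and protonated at C4 with little selectivity, so C4 is corrected in step 10.

**Step 10**
Reactants: **10**
Product: **11** (2S,3R,4S)-tri-O-benzyl ketone
Conditions: DBU (0.2 equiv), CH2Cl2, 0 °C → rt, 4 h
Reagents that add atoms: none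
Why: Base-mediated enolisation of the ketone α-carbon C4 equilibrates to the thermodynamically favoured 3,4-trans isomer (aroyl trans to CH2OBn), giving the all-trans arrangement of the target. C2 and C3 are not acidic and are untouched.

**Step 11**
Reactants: **11**
Product: **12** target, (2S,3R,4S)-4-(4-hydroxy-3,5-dimethoxybenzoyl)-2-(4-hydroxy-3,5-dimethoxyphenyl)-3-(hydroxymethyl)tetrahydrofuran
Conditions: H2 (1 atm), 10% Pd/C, EtOAc/EtOH 1:1, rt, 3 h
Reagents that add atoms: none (H2 only; toluene is lost)
Why: Hydrogenolysis cleaves the two aryl benzyl ethers and the alkyl benzyl ether under mild, neutral conditions. The aryl ketone and the benzylic THF ether survive the short reaction time.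

## Compound list
1 | syringaldehyde | COc1cc(C=O)cc(OC)c1O | starting material
2 | 4-(benzyloxy)-3,5-dimethoxybenzaldehyde | COc1cc(C=O)cc(OC)c1OCc1ccccc1 | intermediate
3 | (±)-1-aryl-prop-2-en-1-ol | C=CC(O)c1cc(OC)c(OCc2ccccc2)c(OC)c1 | intermediate
4 | aryl vinyl ketone | C=CC(=O)c1cc(OC)c(OCc2ccccc2)c(OC)c1 | intermediate
5 | (S)-1-aryl-prop-2-en-1-ol | C=C[C@H](O)c1cc(OC)c(OCc2ccccc2)c(OC)c1 | intermediate
6 | 2-(hydroxymethyl)-1-aryl-prop-2-en-1-one | C=C(CO)C(=O)c1cc(OC)c(OCc2ccccc2)c(OC)c1 | intermediate
7 | 2-(bromomethyl)-1-aryl-prop-2-en-1-one | C=C(CBr)C(=O)c1cc(OC)c(OCc2ccccc2)c(OC)c1 | intermediate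
8 | (S)-diene ether | C=C[C@H](OCC(=C)C(=O)c1cc(OC)c(OCc2ccccc2)c(OC)c1)c1cc(OC)c(OCc2ccccc2)c(OC)c1 | intermediate
9 | (S)-2-aryl-4-aroyl-2,5-dihydrofuran | COc1cc(cc(OC)c1OCc1ccccc1)C(=O)C1=C[C@@H](c2cc(OC)c(OCc3ccccc3)c(OC)c2)OC1 | intermediate
10 | 2,3-trans Giese adduct (C4 epimeric mixture, C4 undefined) | COc1cc(cc(OC)c1OCc1ccccc1)C(=O)C1CO[C@H](c2cc(OC)c(OCc3ccccc3)c(OC)c2)[C@H]1COCc1ccccc1 | intermediate
11 | (2S,3R,4S)-tri-O-benzyl ketone | COc1cc(cc(OC)c1OCc1ccccc1)C(=O)[C@@H]1CO[C@H](c2cc(OC)c(OCc3ccccc3)c(OC)c2)[C@H]1COCc1ccccc1 | intermediate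
12 | target | COc1cc(C(=O)[C@@H]2CO[C@H](c3cc(OC)c(O)c(OC)c3)[C@H]2CO)cc(OC)c1O | target

## Totals
- Total steps: 11.
- Longest linear sequence: 10 steps (1 → 2 → 3 → 4 → 6 → 7 → 8 → 9 → 10 → 11 → 12 via the bromide branch; the chiral-alcohol branch is 9 steps).

## Three steps most likely to fail
1. **Step 9 (photoredox Giese).** The γ-C2–H of the enone is acidic, so the basic conditions could racemise C2, and the facial selectivity could be poor.
   Fallback (different approach): Cu-catalysed, TMSCl-assisted conjugate addition of vinylMgBr to **9**, anti to the C2-aryl group. Then OsO4/NaIO4 cleavage and chemoselective aldehyde reduction (NaBH(OAc)3, −78 °C) give the same CH2OH-bearing THF.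
2. **Step 8 (RCM).** The electron-poor 1,1-disubstituted acrylophenone and the hindered aryl-substituted allylic ether may give low conversion or isomerise to the furan.
   Fallback (different approach): use commercial methyl 2-(bromomethyl)acrylate in place of **7**, so RCM gives the 2,5-dihydrofuran-4-carboxylate. Run the Giese on the enoate, then convert the ester to the aryl ketone through its Weinreb amide and ArMgBr.
3. **Step 11 (global hydrogenolysis).** The aryl ketone could be over-reduced, or the benzylic C2–O bond could be cleaved.
   Fallback (different approach): carry the phenols as MOM ethers and the primary alcohol as TBS from the start, using MOM-protected syringaldehyde and TBSOCH2CO2H in the Giese step. Deprotect non-reductively with ZnBr2/n-PrSH followed by Et3N·3HF.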